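**Remark on the chemistry:** the target SMILES contains no stereocentre and no stereogenic double bond (the prenyl alkene carries two methyl groups on one carbon). The compound is achiral, so "single enantiomer" is met trivially and the route needs no stereocontrol.

## Structural features

The target is a dihydrochalcone. Ring A is a phloroglucinol nucleus whose O1/C4a edge is annulated to a 2,2-dimethyl-3,4-dihydro-2H-pyran (a chroman: O1, C2(CH3)2, C3H2, C4H2). Ring B is a 1,3,4,5-tetrasubstituted benzene (C1 chain, C3–OH, C4–OCH3, C5–prenyl). The rings are joined by a C(=O)–CH2–CH2 bridge.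

The ketone carbon sits on C6 of the chroman, between the free C5–OH and C7–OH and para to O1 (the "linear" 6-acyl isomer). C6 and C8 of a 5,7-dioxygenated chroman are both doubly ortho-activated, so electrophilic acylation does not distinguish them, and in an acylphloroglucinol two different hydroxyls can close the pyran ring.

The saturated bridge must be made in the presence of the trisubstituted prenyl alkene, which rules out a late catalytic hydrogenation of an enone. Three free phenols, the acid-sensitive prenyl group and the very electron-rich ring A limit the use of strong acids and oxidants.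

In ring B the methoxy oxygen is the central one of three contiguous substituents and the chain is para to it, a pattern that electrophilic substitution of a guaiacol does not give.

The key step exploits the two hydroxyls (on C5 and C7) that flank the carbonyl-bearing C6. At the aldehyde oxidation level each is a built-in anionic ligand that holds a metal next to the formyl C–H bond. The C(=O)–CH2 bond of the bridge can therefore be made by adding that C–H across a vinyl group on C1 of ring B, which gives the saturated ketone directly with the prenyl alkene as a spectator.

## Logic of the disconnections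

**9 to 4 and 8.** The C(=O)–CH2 bond of the bridge is cut, with the hydrogen on the benzylic CH2 returned to the carbonyl carbon. In one sentence: 9 is made by rhodium-catalysed, phenoxide-chelation-assisted addition of the formyl C–H bond of 4 across the vinyl group of 8. The cut falls at the hindered di-ortho-hydroxy aryl ketone and splits the molecule into halves of 12 and 14 carbons. It removes the need for any enone, any reduction and any protecting group. The forward step must add to the vinyl group with linear regiochemistry and must leave the prenyl alkene untouched.

**4 to 3.** The two hydrogens on C3 and C4 of the pyran ring are removed (C3=C4 alkene). The chromene is the form in which the ring can be closed regiospecifically. The forward hydrogenation must spare the formyl group.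

**3 to 2.** The C4–C4a bond is cut, which opens the pyran to an aryl 1,1-dimethylpropargyl ether. The gain is that the ring oxygen is fixed as the para oxygen before the ring exists. The forward step must form the C–C bond without breaking the O–C bond, and the two ring carbons ortho to the ether must be equivalent.

**2 to 1.** The O–C(CH3)2 bond is cut. 1 is symmetric (C3 and C5 equivalent, the two chelated hydroxyls equivalent), so the only selectivity required is O-alkylation of the unique para hydroxyl over the two ortho ones.

**8 to 7.** The vinyl C=C bond is cut back to the aldehyde C=O (one-carbon olefination). This keeps ring B in the benzaldehyde series, where its substitution pattern is accessible. The forward step must tolerate a free phenol.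

**7 to 6.** The aryl C5–CH2 bond of the prenyl group is cut to an aryl bromide and a prenyl nucleophile. The forward coupling must bond at the unsubstituted terminus of the allyl unit.

**6 to 5.** The O–CH3 bond is cut. The forward methylation must choose the hydroxyl para to the formyl group over the meta one.

## Other disconnections considered

**Alternative 1:** the first route that comes to mind cuts Cα–Cβ of the bridge.
- Forward: Claisen–Schmidt condensation of the methyl ketone A1 (6-acetyl-5,7-bis(methoxymethoxy)-2,2-dimethylchroman) with aldehyde A2 (the MOM ether of 7) to chalcone A3, then 1,4-reduction and removal of three MOM groups.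
- Reason to prefer the chosen plan: the aldol bond is not where the difficulty lies. All three phenols must be masked, because free 2',6'-dihydroxychalcones close to flavanones and phenoxides deactivate both partners. The enone must then be reduced without touching the prenyl alkene, so Pd/H2 is excluded. Protection, reduction and deprotection add four to five steps that the hydroacylation avoids by forming the CH2CH2 unit at the right oxidation level.

**Alternative 2:** cut the aryl C6–C(=O) bond.
- Forward: Friedel–Crafts or Houben–Hoesch acylation of chromandiol A4 with acid A5 or its nitrile.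
- Reason to prefer the chosen plan: in A4, C6 (between two OH) and C8 (between OH and O1) are both doubly ortho-activated and C8 is the less hindered. The angular ketone A6 should therefore accompany or outweigh the target, and nothing in A4 steers the electrophile to C6. The acids needed (BF3·OEt2, ZnCl2/HCl, polyphosphoric acid) would also protonate the prenyl alkene of A5. In the chosen plan the carbon on C6 is present from symmetric 1, where no regiochemical question arises.

**Alternative 3:** cut the CH2–aryl bond (Cβ to C1 of ring B).
- Forward: Pd-catalysed ring-opening cross-coupling of cyclopropanol A7 (a ketone homoenolate equivalent) with aryl bromide A8, then MOM removal.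
- Reason to prefer the chosen plan: this also gives the saturated ketone directly, but A7 needs the methyl ketone, two protections, an enol silane and a Simmons–Smith step. A8 needs bromine para to OMe and meta to OH, which no electrophilic bromination of the phenol reaches, and the cheap ring-B building blocks carry carbon, not halogen, at that position. β-Hydride elimination from the palladium homoenolate is a further risk. The step count would be roughly double for the same bridge.

Key step: step 7

## Route

Step 1
Reactants: 1 2,4,6-trihydroxybenzaldehyde
Product: 2 2,6-dihydroxy-4-[(2-methylbut-3-yn-2-yl)oxy]benzaldehyde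
Conditions: 3-chloro-3-methylbut-1-yne (1.2 equiv), K2CO3 (1.05 equiv), KI (cat.), CuI (cat.), acetone, 55 °C
Reagents that add atoms: 3-chloro-3-methylbut-1-yne, CC(C)(Cl)C#C
Why: Williamson-type O-alkylation with a tertiary propargylic chloride (copper-assisted substitution); the 4-OH, para to the formyl group, is the most acidic and least hindered hydroxyl, while the two ortho hydroxyls are deactivated by hydrogen bonding to and shielding by the formyl group, so one equivalent of weak base should alkylate O4 only, and the bulky electrophile disfavours a second alkylation.

Step 2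
Reactants: 2 2,6-dihydroxy-4-[(2-methylbut-3-yn-2-yl)oxy]benzaldehyde
Product: 3 5,7-dihydroxy-2,2-dimethyl-2H-chromene-6-carbaldehyde
Conditions: [(JohnPhos)Au(MeCN)]SbF6 (2 mol %), 1,2-dichloroethane, rt to 50 °C
Reagents that add atoms: none
Why: Gold(I)-catalysed 6-endo-dig intramolecular hydroarylation of an aryl propargyl ether (Friedel–Crafts-type attack of the ring carbon on the π-activated alkyne, then protodeauration); C3 and C5 of 2 are equivalent by symmetry and the ether oxygen never leaves its aryl carbon, so only the 6-formyl (linear) chromene can form, and the gem-dimethyl group favours closure.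

Step 3
Reactants: 3 5,7-dihydroxy-2,2-dimethyl-2H-chromene-6-carbaldehyde
Product: 4 5,7-dihydroxy-2,2-dimethyl-3,4-dihydro-2H-chromene-6-carbaldehyde
Conditions: H2 (1 atm), 5% Pd/C, EtOAc, rt, stopped after 1 equiv H2
Reagents that add atoms: none
Why: Heterogeneous catalytic hydrogenation of the cis-disubstituted styrenic C3=C4 bond; the formyl group, a chelated vinylogous acid on a very electron-rich ring, should be reduced much more slowly, and no stereocentre arises because C2 carries two methyl groups.

Step 4
Reactants: 5 3-bromo-4,5-dihydroxybenzaldehyde
Product: 6 3-bromo-5-hydroxy-4-methoxybenzaldehyde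
Conditions: MeI (1.1 equiv), Li2CO3 (1.2 equiv), DMF, 45 °C
Reagents that add atoms: iodomethane, CI
Why: Regioselective mono-O-methylation of a catechol (Williamson ether synthesis); the 4-OH is para to the formyl group and ortho to bromine and is therefore far more acidic than the meta 5-OH, so the weak base forms only the 4-phenoxide, the normal selectivity for 3,4-dihydroxybenzaldehydes.

Step 5
Reactants: 6 3-bromo-5-hydroxy-4-methoxybenzaldehyde
Product: 7 3-hydroxy-4-methoxy-5-(3-methylbut-2-en-1-yl)benzaldehyde
Conditions: prenyl-Bpin (1.5 equiv), Pd-PEPPSI-IPent (3 mol %), K3PO4 (3 equiv), THF/H2O, 65 °C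
Reagents that add atoms: 4,4,5,5-tetramethyl-2-(3-methylbut-2-en-1-yl)-1,3,2-dioxaborolane (prenyl-Bpin), CC(C)=CCB1OC(C)(C)C(C)(C)O1
Why: Suzuki–Miyaura coupling of an aryl bromide with a prenylboronate under ligand control of α-selectivity; the bulky NHC on palladium should place Pd on the unsubstituted allyl terminus before reductive elimination, giving the linear 3-methylbut-2-enyl arene and not the 1,1-dimethylallyl isomer, and aldehyde and phenoxide are tolerated under aqueous phosphate.

Step 6
Reactants: 7 3-hydroxy-4-methoxy-5-(3-methylbut-2-en-1-yl)benzaldehyde
Product: 8 5-ethenyl-2-methoxy-3-(3-methylbut-2-en-1-yl)phenol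
Conditions: Ph3PCH3Br (2.5 equiv), KOtBu (2.4 equiv), THF, 0 °C to rt
Reagents that add atoms: methyltriphenylphosphonium bromide, C[P+](c1ccccc1)(c1ccccc1)c1ccccc1.[Br-]
Why: Wittig methylenation with the non-stabilised ylide; the extra equivalent of base covers the phenol, whose phenoxide is meta to the formyl group and does not deactivate it by resonance, and the prenyl alkene is inert.

Step 7
Reactants: 4 5,7-dihydroxy-2,2-dimethyl-3,4-dihydro-2H-chromene-6-carbaldehyde; 8 5-ethenyl-2-methoxy-3-(3-methylbut-2-en-1-yl)phenol (1.5 equiv)
Product: 9 1-(5,7-dihydroxy-2,2-dimethyl-3,4-dihydro-2H-chromen-6-yl)-3-[3-hydroxy-4-methoxy-5-(3-methylbut-2-en-1-yl)phenyl]propan-1-one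
Conditions: [Rh(cod)Cl]2 (2.5 mol %), dppf (6 mol %), K3PO4 (20 mol %), toluene, 80 °C
Reagents that add atoms: none
Why: Chelation-assisted rhodium-catalysed intermolecular alkene hydroacylation with a salicylaldehyde, the closest known reaction type being the Rh/bisphosphine/base coupling of 2-hydroxybenzaldehydes with terminal alkenes. Base forms the rhodium phenoxide of one of the two equivalent ortho hydroxyls of 4, the formyl C–H bond adds oxidatively to give a five-membered acyl(hydrido)rhodium(III) chelate, the vinyl group of 8 inserts into Rh–H, and C–C reductive elimination releases 9 and Rh(I). The chelate is what suppresses decarbonylation, and 4 cannot fail to offer it because both positions ortho to the formyl group carry OH. No ring is closed and no stereocentre is created. The selectivity needed is linear over branched: hydride insertion is reversible, and reductive elimination of a secondary benzylic alkyl next to a 2,6-disubstituted chelated aroyl group under the bulky ferrocenyl bisphosphine is far more congested than that of the primary 2-arylethyl group, so the linear ketone should form (Curtin–Hammett). Chemoselectivity between the two alkenes of 8 follows from substitution: only the monosubstituted vinyl group binds and inserts, and the trisubstituted prenyl alkene does not. The phenol of 8 is meta to the vinyl group, so it cannot chelate and steer insertion to the branched side, and it is less acidic than the formyl-activated hydroxyls of 4, so the phenoxide on rhodium should be that of 4. The step gives the saturated bridge, the hindered di-ortho-hydroxy aryl ketone and the union of the two halves at once, without protecting groups or any reduction.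

## Compound list

1 | 2,4,6-trihydroxybenzaldehyde | O=Cc1c(O)cc(O)cc1O | starting material
2 | 2,6-dihydroxy-4-[(2-methylbut-3-yn-2-yl)oxy]benzaldehyde | O=Cc1c(O)cc(OC(C)(C)C#C)cc1O | intermediate
3 | 5,7-dihydroxy-2,2-dimethyl-2H-chromene-6-carbaldehyde | O=Cc1c(O)cc2OC(C)(C)C=Cc2c1O | intermediate
4 | 5,7-dihydroxy-2,2-dimethyl-3,4-dihydro-2H-chromene-6-carbaldehyde | O=Cc1c(O)cc2OC(C)(C)CCc2c1O | intermediate
5 | 3-bromo-4,5-dihydroxybenzaldehyde | O=Cc1cc(O)c(O)c(Br)c1 | starting material
6 | 3-bromo-5-hydroxy-4-methoxybenzaldehyde | COc1c(O)cc(C=O)cc1Br | intermediate
7 | 3-hydroxy-4-methoxy-5-(3-methylbut-2-en-1-yl)benzaldehyde | COc1c(O)cc(C=O)cc1CC=C(C)C | intermediate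
8 | 5-ethenyl-2-methoxy-3-(3-methylbut-2-en-1-yl)phenol | COc1c(O)cc(C=C)cc1CC=C(C)C | intermediate
9 | 1-(5,7-dihydroxy-2,2-dimethyl-3,4-dihydro-2H-chromen-6-yl)-3-[3-hydroxy-4-methoxy-5-(3-methylbut-2-en-1-yl)phenyl]propan-1-one | COc1c(O)cc(CCC(=O)c2c(O)cc3c(c2O)CCC(C)(C)O3)cc1CC=C(C)C | target

## Step count and least certain steps

Total step count: 7 (two three-step branches and their union). Longest linear sequence: 4 steps (steps 1, 2, 3, 7 or steps 4, 5, 6, 7).

**Step 7 (key step).** The main risk is insertion of the vinylarene with the opposite regiochemistry through a stabilised benzyl–rhodium species, which would lead to the branched α-methyl ketone. Further risks are decarbonylation of the acyl–rhodium intermediate and sequestration of the catalyst by the chelating polyphenolic product.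

The fallback sets out from 4 and 8 and comes back at 9. It makes the same C(=O)–CH2 bond by polar 1,2-addition instead of C–H activation.
- MOMCl/i-Pr2NEt converts 4 into 5,7-bis(methoxymethoxy)-2,2-dimethyl-3,4-dihydro-2H-chromene-6-carbaldehyde F1 and 8 into 5-ethenyl-2-methoxy-1-(methoxymethoxy)-3-(3-methylbut-2-en-1-yl)benzene F2.
- Hydroboration of F2 with 9-BBN (anti-Markovnikov, terminal vinyl much faster than the trisubstituted alkene) and NaOH/H2O2 should give 2-[4-methoxy-3-(methoxymethoxy)-5-(3-methylbut-2-en-1-yl)phenyl]ethan-1-ol F3.
- I2/PPh3/imidazole should give the iodide 5-(2-iodoethyl)-2-methoxy-1-(methoxymethoxy)-3-(3-methylbut-2-en-1-yl)benzene F4.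
- Iodine–lithium exchange (t-BuLi, Et2O, −78 °C) and addition to F1 should give the racemic carbinol 1-[5,7-bis(methoxymethoxy)-2,2-dimethyl-3,4-dihydro-2H-chromen-6-yl]-3-[4-methoxy-3-(methoxymethoxy)-5-(3-methylbut-2-en-1-yl)phenyl]propan-1-ol F5.
- Dess–Martin oxidation should give the ketone 1-[5,7-bis(methoxymethoxy)-2,2-dimethyl-3,4-dihydro-2H-chromen-6-yl]-3-[4-methoxy-3-(methoxymethoxy)-5-(3-methylbut-2-en-1-yl)phenyl]propan-1-one F6.
- HCl/MeOH (rt to 40 °C) should remove the three MOM groups to give 9.

**Step 1.** The risks are over-alkylation to a bis-ether and C-alkylation at C3 by the ambident phloroglucinol-type anion, both of which consume 1 without giving 2.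

The fallback sets out from 1 and comes back at 3, bypassing 2. It builds the pyran ring by condensation, not by O-alkylation. 1 and 3-methylbut-2-enal with catalytic ethylenediammonium diacetate (toluene, 80 °C) should undergo Knoevenagel-type attack of C3 and dehydration to the ortho-quinone methide 2,6-dihydroxy-3-(3-methylbut-2-en-1-ylidene)-4-oxocyclohexa-1,5-diene-1-carbaldehyde F7, which closes by oxa-6π electrocyclisation to 3. Here the ring oxygen is selected by which hydroxyl becomes the quinone methide carbonyl. The more acidic para hydroxyl is expected, and the regiochemistry of the product would have to be confirmed.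

**Step 2.** The risks are slow attack of the ring carbon on the gold-activated alkyne because the formyl group lowers the nucleophilicity of the arene, inhibition of the cationic catalyst by the chelating substrate, and hydration of the alkyne by adventitious water.

The fallback sets out from 2 and comes back at 3. It is the thermal pericyclic cascade (N,N-diethylaniline, 180 °C): aromatic propargyl Claisen rearrangement to the allenylphenol 2,4,6-trihydroxy-3-(3-methylbuta-1,2-dien-1-yl)benzaldehyde F8, then [1,5]-hydrogen shift and oxa-6π electrocyclisation. Gold is preferred in the main route because in this cascade the hydroxyl on the other side of the allenyl group could also take part in the closure.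

**Step 3.** The risk is over-reduction of the formyl group on the palladium surface (to the benzylic alcohol and on to the methyl group).

The fallback sets out from 3 and comes back at 4. It replaces surface hydrogenation by concerted hydrogen transfer from diimide, generated from dipotassium azodicarboxylate and acetic acid in MeOH at rt. Diimide does not reduce the polarised C=O bond.

**Step 5.** The risks are bond formation at the substituted terminus of the allyl unit (giving the 1,1-dimethylallyl arene), protodeboronation of the prenylboronate, and slow oxidative addition to the electron-rich phenoxide.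

The fallback sets out from 6 and comes back at 7. It builds the prenyl group in two C–C events. Suzuki–Miyaura coupling of 6 with allyl-Bpin, for which no α/γ question exists, should give 3-hydroxy-4-methoxy-5-(prop-2-en-1-yl)benzaldehyde F9. Cross-metathesis of F9 with 2-methylbut-2-ene (second-generation ruthenium NHC benzylidene catalyst, CH2Cl2, 40 °C) should then give 7.

## Further compounds

F1 | step 7 | 5,7-bis(methoxymethoxy)-2,2-dimethyl-3,4-dihydro-2H-chromene-6-carbaldehyde | O=Cc1c(OCOC)cc2OC(C)(C)CCc2c1OCOC
F2 | step 7 | 5-ethenyl-2-methoxy-1-(methoxymethoxy)-3-(3-methylbut-2-en-1-yl)benzene | COCOc1cc(C=C)cc(CC=C(C)C)c1OC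
F3 | step 7 | 2-[4-methoxy-3-(methoxymethoxy)-5-(3-methylbut-2-en-1-yl)phenyl]ethan-1-ol | COCOc1cc(CCO)cc(CC=C(C)C)c1OC
F4 | step 7 | 5-(2-iodoethyl)-2-methoxy-1-(methoxymethoxy)-3-(3-methylbut-2-en-1-yl)benzene | COCOc1cc(CCI)cc(CC=C(C)C)c1OC
F5 | step 7 | 1-[5,7-bis(methoxymethoxy)-2,2-dimethyl-3,4-dihydro-2H-chromen-6-yl]-3-[4-methoxy-3-(methoxymethoxy)-5-(3-methylbut-2-en-1-yl)phenyl]propan-1-ol (racemic) | COCOc1cc(CCC(O)c2c(OCOC)cc3OC(C)(C)CCc3c2OCOC)cc(CC=C(C)C)c1OC
F6 | step 7 | 1-[5,7-bis(methoxymethoxy)-2,2-dimethyl-3,4-dihydro-2H-chromen-6-yl]-3-[4-methoxy-3-(methoxymethoxy)-5-(3-methylbut-2-en-1-yl)phenyl]propan-1-one | COCOc1cc(CCC(=O)c2c(OCOC)cc3OC(C)(C)CCc3c2OCOC)cc(CC=C(C)C)c1OC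
F7 | step 1 | 2,6-dihydroxy-3-(3-methylbut-2-en-1-ylidene)-4-oxocyclohexa-1,5-diene-1-carbaldehyde | O=CC1=C(O)C(=CC=C(C)C)C(=O)C=C1O
F8 | step 2 | 2,4,6-trihydroxy-3-(3-methylbuta-1,2-dien-1-yl)benzaldehyde | O=Cc1c(O)cc(O)c(C=C=C(C)C)c1O
F0 | step 3 | none | none
F9 | step 5 | 3-hydroxy-4-methoxy-5-(prop-2-en-1-yl)benzaldehyde | COc1c(O)cc(C=O)cc1CC=C
A1 | alternative 1 | 1-[5,7-bis(methoxymethoxy)-2,2-dimethyl-3,4-dihydro-2H-chromen-6-yl]ethan-1-one | CC(=O)c1c(OCOC)cc2OC(C)(C)CCc2c1OCOC
A2 | alternative 1 | 4-methoxy-3-(methoxymethoxy)-5-(3-methylbut-2-en-1-yl)benzaldehyde | COCOc1cc(C=O)cc(CC=C(C)C)c1OC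
A3 | alternative 1 | (E)-1-[5,7-bis(methoxymethoxy)-2,2-dimethyl-3,4-dihydro-2H-chromen-6-yl]-3-[4-methoxy-3-(methoxymethoxy)-5-(3-methylbut-2-en-1-yl)phenyl]prop-2-en-1-one | COCOc1cc(/C=C/C(=O)c2c(OCOC)cc3OC(C)(C)CCc3c2OCOC)cc(CC=C(C)C)c1OC
A4 | alternative 2 | 2,2-dimethyl-3,4-dihydro-2H-chromene-5,7-diol | CC1(C)CCc2c(O)cc(O)cc2O1
A5 | alternative 2 | 3-[3-hydroxy-4-methoxy-5-(3-methylbut-2-en-1-yl)phenyl]propanoic acid | COc1c(O)cc(CCC(=O)O)cc1CC=C(C)C
A6 | alternative 2 | 1-(5,7-dihydroxy-2,2-dimethyl-3,4-dihydro-2H-chromen-8-yl)-3-[3-hydroxy-4-methoxy-5-(3-methylbut-2-en-1-yl)phenyl]propan-1-one | COc1c(O)cc(CCC(=O)c2c(O)cc(O)c3CCC(C)(C)Oc23)cc1CC=C(C)C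
A7 | alternative 3 | 1-[5,7-bis(methoxymethoxy)-2,2-dimethyl-3,4-dihydro-2H-chromen-6-yl]cyclopropan-1-ol | COCOc1cc2OC(C)(C)CCc2c(OCOC)c1C1(O)CC1
A8 | alternative 3 | 5-bromo-2-methoxy-1-(methoxymethoxy)-3-(3-methylbut-2-en-1-yl)benzene | COCOc1cc(Br)cc(CC=C(C)C)c1OC
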